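## Analysis of the target

The target is a polyprenylated acylphloroglucinol built on a bicyclo[3.3.1]nonane-2,4,9-trione. Ring A (C1–C2–C3–C4–C5–C9) holds the enolised β-triketone with a 2,4,5-trihydroxybenzoyl group on C3. Ring B (C1–C8–C7–C6–C5–C9) holds all four side chains, and C9 is the bridging ketone.

There are four stereocentres: the quaternary bridgeheads C1 and C5 (one prenyl each), the tertiary C7 (prenyl) and the quaternary C8 (methyl and 4-methylpent-3-enyl, "homoprenyl"). On the chair of ring B the bonds C1–C2 and C5–C4 are cis and diaxial, and all three prenyl groups are equatorial. The C8 methyl is axial on the side of the C9 bridge and cis to the C7 prenyl; the homoprenyl chain is equatorial and trans to the C7 prenyl.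

The sensitive groups are four trisubstituted alkenes (acid, electrophilic oxidants, hydrogenation), the acidic, metal-chelating acyl-triketone (which can also cyclise onto a prenyl group under acid) and the hydroxyhydroquinone ring, which oxidises in air once it is free and basic.

The difficulty is congestion: C1 and C8 are adjacent quaternary carbons, C9 lies between two quaternary carbons, and the two arms that become ring A must be brought cis-diaxial.

The strategy rests on the array C2 ketone / C3 aroyl / C4 enol. The C2 carbonyl and the aroyl carbonyl are 1,3-related through C3, so this array is the N–O-cleaved and hydrolysed form of an isoxazole fused to ring A at C2–C3 that carries the aryl ring on its oxygen-bearing carbon.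

## Retrosynthetic reasoning

**31 ⇒ 30 ⇒ 29 ⇒ 28 (no skeletal bond cut).** The three phenols are freed last from tris-MOM ether 30. Compound 30 comes from enaminone 29 by exchange of the C2 amino group for oxygen, and 29 from isoxazole 28 by reductive N–O cleavage. The isoxazole oxygen becomes the aroyl oxygen and the nitrogen marks C2. What is gained is that the acidic, chelating triketone and the air-sensitive triphenol exist only in the last two steps.

**28 ⇒ 26 (through nitrile oxide 27): bonds C2–C3 and O–C(aryl).** Cutting both bonds of the isoxazole removes ring A and the heterocycle together. It leaves aldoxime ynone 26, a ring B cyclohexanone that already holds all four stereocentres. Neither bond ends at a stereocentre, so the forward step has no stereochemical task. It only has to join the nitrile oxide carbon on C1 to the α-carbon of the ynone on C5 across the two diaxial arms, and the tether allows no other regiochemistry.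

**26 ⇒ 25 ⇒ 24 (oxidation level).** The oxime is traced to keto aldehyde ynone 25, and both new carbonyl groups of 25 to diol 24. The aldehyde and the ynone are thus created only after all enolate and organocopper chemistry is over. The oxime is made after the ynone because no oxidation of a propargylic alcohol is expected to spare a free aldoxime.

**24 ⇒ 21 (through 23): bond C1–C2.** C2 is introduced as a hydroxymethyl group on the C1 enolate of ketone 21. At that stage C5 is already quaternary, so C1 is the only enolisable position and regiochemistry is not in question. The smallest possible electrophile is used at the most crowded centre, and it must enter cis to the C5 arm.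

**21 ⇒ 19 ⇒ 17 + 18: bonds C1–prenyl and C8–homoprenyl.** Conjugate addition of the homoprenyl unit from bromide 18 to enone 17 creates quaternary C8 anti to the neighbouring C7 prenyl. It also delivers the C1 enolate regiospecifically, stored as silyl enol ether 19 and then alkylated with prenyl bromide 12. The prenyl group goes on C1 before C2 because the second group at C1 is the one expected to end up axial.

**17 ⇒ 14 + 5 and 14 ⇒ 11 + 12: bonds C5–C4 and C5–prenyl.** Both C5 substituents are attached at the enone stage through the kinetic α′-enolate of 11: first prenyl, then the aryl ynal 5 in an aldol addition. C5 is completed before C8 and C1 so that no later step has to choose between two enolisable α-positions. An aldol adduct, kept as a silyl ether, is used instead of an ynone because an ynone would not survive the organocopper step.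

**11 ⇒ 9 ⇒ 8 ⇒ 6 + 7: C8–methyl, ring B, and the C7 stereocentre.** The C8 methyl of enone 11 comes from conjugate methylation of enone 9 with re-formation of the double bond. Enone 9 comes from keto aldehyde 8 by aldol condensation, and 8 from aldehyde 6 and butenone 7 by an enamine-catalysed Michael addition. This is the only step under external asymmetric control; C5, C8 and C1 are all relayed from C7.

**5 ⇒ 3 ⇒ 2 ⇒ 1: the aryl ynal.** Ynal 5 is derived from dibromoalkene 3, this from protected aldehyde 2, and 2 from commercial 1, by protection, one-carbon homologation to the alkyne and formylation.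

## Alternatives that were turned down

**Alternative 1:** The disconnection is the C1–C8 bond of ring B. The substrate is the monocyclic, dearomatised acylphloroglucinol A1, which carries a prenyl and an E-geranyl chain on C5, a prenyl on enol carbon C1 and the aroyl group as its triacetate. In the forward step an electrophilic phenylselenium reagent, activated by a Lewis acid, converts the C7=C8 alkene into a seleniranium ion. Enol carbon C1 opens it at C8 to give the 7-phenylselanyl bicycle A2.
- In favour: it is biomimetic, it makes the hardest bond (two adjacent quaternary carbons) and ring B in one step, the aroyl group is present from the start, and the sequence would be clearly shorter. On step economy it is stronger than the chosen route.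
- Against: the selenium electrophile must select one of five trisubstituted alkenes in A1. Attack by an enol oxygen competes with attack by C1. The configuration at C8 and the relation of C1 to C5 depend on a chair-versus-boat folding with no strong bias. C7 emerges bearing selenium and must be turned into a prenyl-bearing stereocentre by a radical C–C bond formation of uncertain facial and regiochemical outcome. The absolute configuration would have to be set by an enantioselective dearomatising alkylation at C5 of A1.
- Comparison: the chosen route is longer, but each stereocentre has an identifiable controlling element and the ring-forming step can give only one constitution.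

**Alternative 2:** The disconnection is C5–C9. The substrate is the cyclooctane-1,3-dione A3, with the methyl ester on quaternary C1. Two equivalents of a lithium amide give the dianion, whose terminal carbon C5 attacks the ester carbon across the ring and closes both six-membered rings, giving trione A4 without the C3 aroyl group.
- In favour: one bond closes both rings, the cis geometry of the bridge is enforced by the ring, and a trione of type A4 is a familiar substrate for C3 acylation. On the certainty of the cis-bridge geometry it is at least as strong as the chosen route.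
- Against: A3 is an eight-membered ring with adjacent quaternary C1 and C8 and the C7 stereocentre, so stereocontrolled access to it is as demanding as the target. C5 becomes quaternary in a transannular attack on a neopentyl ester, and its configuration is set there without a clear bias. The product gains no new acidic position, so methoxide can reopen the non-enolisable C9 ketone by retro-Claisen cleavage. The hindered, chelating trione still has to be aroylated at C3.
- Comparison: the chosen route sets the ring B stereocentres on a six-membered ring with well-understood conformations and brings the aroyl carbon in during ring closure.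

**Alternative 3:** The disconnections are C8–CH3 and C7–prenyl on a preformed bicycle. The substrate is the C6-oxo enone A5, with the homoprenyl chain on C8 and a C7=C8 double bond. A methyl cuprate adds to C8 from the face of the C9 bridge, and the resulting C6 enolate is alkylated at C7 with 12 to give A6.
- In favour: the rigid cage gives a clear facial bias at C8, stronger than any control available on a monocycle, and the bridgeheads are made early, so the diaxial-arm problem does not arise. On control at C8 it is stronger than the chosen route.
- Against: the conjugate addition must create quaternary C8 beside the quaternary bridgehead C1 on a hindered bridged enone. The C7 alkylation must place the prenyl group exo. The C6 ketone is an extra oxygen that must be removed in the presence of three other carbonyl groups and four alkenes. Enol ether hydrolysis and C3 aroylation remain.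
- Comparison: the chosen route sets C7 and C8 by anti-selective conjugate addition to a 4-substituted cyclohexenone, carries no superfluous oxygen, and installs the aroyl carbon in the ring closure.

Key step: step 14

Remark: the acyl-triketone of 30 and 31 is tautomeric and is written as its C4 enol; 5-methylhex-4-enal (6) is taken as a purchased aldehyde. Atom numbers C1–C9 of the target are used for all ring B intermediates.

## Route

Step 1
Reactants: 1 2,4,5-trihydroxybenzaldehyde
Product: 2 2,4,5-tris(methoxymethoxy)benzaldehyde
Conditions: MOMCl, iPr2NEt, CH2Cl2, 0 °C → rt, Ar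
Reagents that add atoms: chloromethyl methyl ether, COCCl
Why: Base-mediated O-alkylation (MOM acetal formation) of the three phenols; the amine takes up HCl and the aldehyde is not touched.

Step 2
Reactants: 2 2,4,5-tris(methoxymethoxy)benzaldehyde
Product: 3 1-(2,2-dibromoethenyl)-2,4,5-tris(methoxymethoxy)benzene
Conditions: CBr4, PPh3, Et3N, CH2Cl2, 0 °C
Reagents that add atoms: tetrabromomethane, BrC(Br)(Br)Br
Why: Dibromo-olefination of the aldehyde (first stage of the Corey–Fuchs homologation); Et3N keeps the medium non-acidic for the MOM ethers.

Step 3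
Reactants: 3 1-(2,2-dibromoethenyl)-2,4,5-tris(methoxymethoxy)benzene
Product: 5 3-[2,4,5-tris(methoxymethoxy)phenyl]prop-2-ynal, via lithium acetylide 4 (not isolated)
Conditions: n-BuLi (2.1 equiv), THF, −78 °C; DMF, −78 → 0 °C; aq. KH2PO4
Reagents that add atoms: N,N-dimethylformamide, CN(C)C=O
Why: Br/Li exchange, α-elimination with Fritsch–Buttenberg–Wiechell shift and deprotonation give acetylide 4, which is formylated by DMF; the buffered quench releases the ynal without conjugate addition of dimethylamine.

Step 4
Reactants: 6 5-methylhex-4-enal; 7 but-3-en-2-one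
Product: 8 (2S)-2-(3-methylbut-2-en-1-yl)-5-oxohexanal
Conditions: (S)-2-[methoxy(diphenyl)methyl]pyrrolidine (5 mol %), ethyl 3,4-dihydroxybenzoate (20 mol %), neat, 4 °C
Reagents that add atoms: none
Why: Enamine-catalysed asymmetric Michael addition; the diarylmethyl group of the (S)-catalyst shields one face of the E-enamine, so the enone adds to the open face and sets the future C7 centre in the S configuration of 8.

Step 5
Reactants: 8 (2S)-2-(3-methylbut-2-en-1-yl)-5-oxohexanal
Product: 9 (4S)-4-(3-methylbut-2-en-1-yl)cyclohex-2-en-1-one
Conditions: LiOH, iPrOH, rt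
Reagents that add atoms: none
Why: Intramolecular aldol condensation of the methyl ketone onto the aldehyde closes ring B; under mild base, cyclisation should outrun enolisation of the aldehyde α-carbon, and in 9 that centre is γ and no longer readily epimerised.

Step 6
Reactants: 9 (4S)-4-(3-methylbut-2-en-1-yl)cyclohex-2-en-1-one
Product: 11 (4S)-3-methyl-4-(3-methylbut-2-en-1-yl)cyclohex-2-en-1-one, via lithium enolate 10 (not isolated)
Conditions: Me2CuLi (from MeLi, CuI), Et2O, −78 °C; then PhS(Cl)=NtBu, THF, −78 °C → rt
Reagents that add atoms: lithium dimethylcuprate, [Li+].C[Cu-]C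
Why: Cuprate conjugate addition places the future C8 methyl, and enolate 10 is dehydrogenated in the same flask (Mukaiyama dehydrogenation: S-sulfenylation at the α-carbon, then syn-elimination of the sulfenamide); the transient β-stereocentre is erased and C7 is untouched.

Step 7
Reactants: 11 (4S)-3-methyl-4-(3-methylbut-2-en-1-yl)cyclohex-2-en-1-one; 12 prenyl bromide
Product: 14 C5-prenyl enone (3-methyl-4,6-diprenylcyclohex-2-enone; both C5 epimers), via lithium dienolate 13 (not isolated)
Conditions: LiN(iPr)2, THF, −78 °C; 12, HMPA, −78 → −20 °C
Reagents that add atoms: none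
Why: Kinetic α′-deprotonation gives the cross-conjugated enolate 13 without touching the γ-hydrogen on C7, and SN2 alkylation installs the C5 prenyl; the C5 configuration is immaterial because C5 is enolised again.

Step 8
Reactants: 14 C5-prenyl enone; 5 3-[2,4,5-tris(methoxymethoxy)phenyl]prop-2-ynal
Product: 17 C5-quaternary enone triethylsilyl ether (both carbinol epimers), via lithium dienolate 15 (not isolated), via lithium aldolate 16 (not isolated)
Conditions: LiN(iPr)2, THF, −78 °C; 5, −78 °C; Et3SiOTf, −78 °C
Reagents that add atoms: triethylsilyl trifluoromethanesulfonate, CC[Si](CC)(CC)OS(=O)(=O)C(F)(F)F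
Why: Aldol addition of the tetrasubstituted α′-enolate 15 to the ynal creates quaternary C5; the aldehyde should enter anti to the pseudoaxial C7 prenyl (1,3-relationship), so the C4 arm ends trans and the C5 prenyl cis to the C7 prenyl. Silylation of aldolate 16 at low temperature blocks retro-aldol cleavage, and the carbinol configuration is irrelevant because C4 is oxidised later.

Step 9
Reactants: 17 C5-quaternary enone triethylsilyl ether; 18 5-bromo-2-methylpent-2-ene
Product: 19 trimethylsilyl enol ether (C9–O–SiMe3 with C9=C1)
Conditions: Me2C=CHCH2CH2MgBr (from 18, Mg, THF), CuBr·SMe2 (20 mol %), Me3SiCl, HMPA, THF, −78 → −40 °C; Et3N, pentane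
Reagents that add atoms: chlorotrimethylsilane, C[Si](C)(C)Cl
Why: Copper-catalysed conjugate addition of the Grignard reagent, accelerated by Me3SiCl, forms quaternary C8; the nucleophile adds anti to the adjacent C7 prenyl, which puts the homoprenyl chain trans and the methyl cis to that prenyl, and the enolate is trapped regiospecifically as 19.

Step 10
Reactants: 19 trimethylsilyl enol ether; 12 prenyl bromide
Product: 21 C1-prenyl ketone (both C1 epimers), via lithium enolate 20 (not isolated)
Conditions: MeLi, THF, 0 °C → rt; 12, HMPA, −78 → 0 °C
Reagents that add atoms: none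
Why: MeLi cleaves the Si–O bond to the regio-defined lithium enolate 20, which is C-alkylated by the reactive allylic bromide; the C1 configuration is not fixed here because C1 is enolised once more.

Step 11
Reactants: 21 C1-prenyl ketone
Product: 24 diol (C1 hydroxymethyl and C4 carbinol), via lithium enolate 22 (not isolated), via hydroxymethyl ketone triethylsilyl ether 23 (not isolated)
Conditions: LiN(iPr)2, THF, −78 → −30 °C; HCHO (monomeric, THF), −78 °C; AcOH; then HF·pyridine, 0 °C → rt
Reagents that add atoms: formaldehyde, C=O
Why: C1–H is the only enolisable hydrogen, and aldol addition of enolate 22 to formaldehyde makes quaternary C1; on the ring B half-chair with the C7 prenyl equatorial the electrophile should enter axially, anti to the axial C8 methyl, which places C2 cis to the C5 arm and leaves the prenyl equatorial. Fluoride then removes the silyl ether.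

Step 12
Reactants: 24 diol
Product: 25 keto aldehyde ynone
Conditions: Dess–Martin periodinane, NaHCO3, CH2Cl2, 0 °C → rt
Reagents that add atoms: none
Why: Periodinane oxidation of the primary alcohol to the aldehyde and of the propargylic alcohol to the ynone under buffered, non-nucleophilic conditions; both carbonyl groups sit on quaternary carbons, so nothing can epimerise.

Step 13
Reactants: 25 keto aldehyde ynone
Product: 26 aldoxime ynone (E-oxime)
Conditions: NH2OH·HCl (1.05 equiv), NaOAc, EtOH/THF, 0 °C
Reagents that add atoms: hydroxylamine (as hydrochloride), NO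
Why: Oxime condensation at the aldehyde, by far the most electrophilic and least hindered carbonyl; the ynone is deactivated by the electron-rich aryl group and shielded by quaternary C5, and C9 lies between two quaternary carbons.

Step 14
Reactants: 26 aldoxime ynone
Product: 28 isoxazole-fused bicyclo[3.3.1]nonane, via nitrile oxide 27 (not isolated)
Conditions: PhI(OAc)2, MeOH/CH2Cl2, 0 °C → rt, 0.005 M
Reagents that add atoms: none
Why: PhI(OAc)2 dehydrogenates the aldoxime (ligand exchange at iodine on the oxime oxygen, loss of PhI and AcOH) to nitrile oxide 27. 27 then undergoes a concerted, thermally allowed [3+2] cycloaddition with the ynone in which carbon C2 bonds to C3, the α-carbon of the ynone, and the oxide oxygen bonds to the aryl-bearing β-carbon. The closest known reaction type is the intramolecular nitrile oxide–alkyne cycloaddition that gives ring-fused isoxazoles from alkynyl aldoximes; what is untested is that the tether here is a pair of 1,3-diaxial arms on a cyclohexanone, so the carbocycle that closes is a bridge. Ring A closes as the six-membered tether ring (6-exo-dig with respect to the new C2–C3 bond), and the isoxazole is the five-membered ring of the cycloaddition itself. No stereocentre is formed and C1, C5, C7 and C8 are not touched. Regioselectivity is imposed by the tether and agrees with the electronic preference of conjugated ynones for oxygen attack at the β-carbon. Chemoselectivity over the four trisubstituted alkenes (above all the homoprenyl alkene on C8, which could close a fused six-membered ring) and over furoxan formation is needed; it should be secured by the electron-poor ynone being the fastest dipolarophile, by the chair with all three prenyl groups equatorial holding the two arms diaxial, by the slow dimerisation of a nitrile oxide on a quaternary carbon, and by high dilution. Aromatisation makes the step irreversible and stores the acyl-triketone as an inert heteroarene.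

Step 15
Reactants: 28 isoxazole-fused bicyclo[3.3.1]nonane
Product: 29 enaminone (C2 amino, C3 aroyl, C4 ketone)
Conditions: Mo(CO)6, MeCN/H2O, 80 °C
Reagents that add atoms: none
Why: Mo(CO)6-mediated reductive cleavage of the isoxazole N–O bond gives the hydrogen-bonded β-amino enone; the reagent leaves isolated alkenes, ketones and MOM ethers alone, unlike catalytic hydrogenation.

Step 16
Reactants: 29 enaminone
Product: 30 tris(methoxymethyl) ether of the target
Conditions: LiOH, 1,4-dioxane/H2O, 80 °C, Ar; then 1 M HCl, 0 °C
Reagents that add atoms: water, O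
Why: Addition–elimination of hydroxide at C2 of the vinylogous amide with loss of ammonia, driven by formation of the delocalised triketone anion; the phenols are still protected, so the hot base meets no oxidisable hydroxyhydroquinone, and the brief cold acidification only protonates the enolate.

Step 17
Reactants: 30 tris(methoxymethyl) ether of the target
Product: 31 target
Conditions: HCl (3 M), MeOH, 40 °C, Ar
Reagents that add atoms: none
Why: Acid-catalysed acetal cleavage of the three aryl MOM ethers with methanol as acceptor; dilute acid, moderate temperature and exclusion of air are chosen to spare the prenyl groups and the hydroxyhydroquinone.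

## Compound list

1 | 2,4,5-trihydroxybenzaldehyde | O=Cc1cc(O)c(O)cc1O | starting material
2 | 2,4,5-tris(methoxymethoxy)benzaldehyde | O=Cc1cc(OCOC)c(OCOC)cc1OCOC | intermediate
3 | 1-(2,2-dibromoethenyl)-2,4,5-tris(methoxymethoxy)benzene | BrC(Br)=Cc1cc(OCOC)c(OCOC)cc1OCOC | intermediate
4 | lithium [2,4,5-tris(methoxymethoxy)phenyl]acetylide | [Li]C#Cc1cc(OCOC)c(OCOC)cc1OCOC | intermediate
5 | 3-[2,4,5-tris(methoxymethoxy)phenyl]prop-2-ynal | O=CC#Cc1cc(OCOC)c(OCOC)cc1OCOC | intermediate
6 | 5-methylhex-4-enal | CC(C)=CCCC=O | starting material
7 | but-3-en-2-one (methyl vinyl ketone) | CC(=O)C=C | starting material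
8 | (2S)-2-(3-methylbut-2-en-1-yl)-5-oxohexanal | O=C[C@H](CC=C(C)C)CCC(C)=O | intermediate
9 | (4S)-4-(3-methylbut-2-en-1-yl)cyclohex-2-en-1-one | O=C1C=C[C@H](CC=C(C)C)CC1 | intermediate
10 | lithium enolate of trans-3-methyl-4-prenylcyclohexanone (methyl trans to prenyl) | [Li]OC1=C[C@@H](C)[C@H](CC=C(C)C)CC1 | intermediate
11 | (4S)-3-methyl-4-(3-methylbut-2-en-1-yl)cyclohex-2-en-1-one | O=C1C=C(C)[C@H](CC=C(C)C)CC1 | intermediate
12 | prenyl bromide (1-bromo-3-methylbut-2-ene) | CC(C)=CCBr | starting material
13 | lithium cross-conjugated dienolate of 11 (C9–OLi, C9=C5) | [Li]OC1=CC[C@@H](CC=C(C)C)C(C)=C1 | intermediate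
14 | 3-methyl-4,6-bis(3-methylbut-2-en-1-yl)cyclohex-2-en-1-one; C7 as in 11, both C5 epimers | O=C1C=C(C)[C@H](CC=C(C)C)CC1CC=C(C)C | intermediate
15 | lithium dienolate of 14 (C9=C5 bearing prenyl) | [Li]OC1=C(CC=C(C)C)C[C@@H](CC=C(C)C)C(C)=C1 | intermediate
16 | lithium aldolate: enone with quaternary C5 carrying prenyl (cis to C7 prenyl) and the 1-lithiooxy-3-arylprop-2-ynyl arm (trans to C7 prenyl) | O=C1C=C(C)[C@H](CC=C(C)C)C[C@@]1(CC=C(C)C)C(O[Li])C#Cc1cc(OCOC)c(OCOC)cc1OCOC | intermediate
17 | triethylsilyl ether of the C5 aldol adduct: 3-methyl-4,6-diprenyl-6-{3-[2,4,5-tris(methoxymethoxy)phenyl]-1-(triethylsilyloxy)prop-2-yn-1-yl}cyclohex-2-en-1-one; arm trans to C7 prenyl, both carbinol epimers | O=C1C=C(C)[C@H](CC=C(C)C)C[C@@]1(CC=C(C)C)C(O[Si](CC)(CC)CC)C#Cc1cc(OCOC)c(OCOC)cc1OCOC | intermediate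
18 | 5-bromo-2-methylpent-2-ene | CC(C)=CCCBr | starting material
19 | trimethylsilyl enol ether (C9=C1) of the conjugate adduct; C8 methyl cis and homoprenyl trans to C7 prenyl | CC(C)=CCC[C@@]1(C)[C@H](CC=C(C)C)C[C@](C(O[Si](CC)(CC)CC)C#Cc2cc(OCOC)c(OCOC)cc2OCOC)(CC=C(C)C)C(O[Si](C)(C)C)=C1 | intermediate
20 | lithium enolate (C9=C1) from 19 | CC(C)=CCC[C@@]1(C)[C@H](CC=C(C)C)C[C@](C(O[Si](CC)(CC)CC)C#Cc2cc(OCOC)c(OCOC)cc2OCOC)(CC=C(C)C)C(O[Li])=C1 | intermediate
21 | ring B ketone with C1–H prenyl (both C1 epimers), quaternary C5 and C8 | CC(C)=CCC[C@@]1(C)[C@H](CC=C(C)C)C[C@](C(O[Si](CC)(CC)CC)C#Cc2cc(OCOC)c(OCOC)cc2OCOC)(CC=C(C)C)C(=O)C1CC=C(C)C | intermediate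
22 | lithium enolate of 21 (C9=C1 bearing prenyl) | CC(C)=CCC[C@@]1(C)[C@H](CC=C(C)C)C[C@](C(O[Si](CC)(CC)CC)C#Cc2cc(OCOC)c(OCOC)cc2OCOC)(CC=C(C)C)C(O[Li])=C1CC=C(C)C | intermediate
23 | C1 hydroxymethyl ketone, C4 triethylsilyl ether; hydroxymethyl cis to the C5 arm | CC(C)=CCC[C@@]1(C)[C@H](CC=C(C)C)C[C@](C(O[Si](CC)(CC)CC)C#Cc2cc(OCOC)c(OCOC)cc2OCOC)(CC=C(C)C)C(=O)[C@@]1(CC=C(C)C)CO | intermediate
24 | diol: C1 hydroxymethyl, C4 propargylic carbinol (both carbinol epimers) | CC(C)=CCC[C@@]1(C)[C@H](CC=C(C)C)C[C@](C(O)C#Cc2cc(OCOC)c(OCOC)cc2OCOC)(CC=C(C)C)C(=O)[C@@]1(CC=C(C)C)CO | intermediate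
25 | ring B ketone with C1 formyl and C5 arylpropynoyl groups | CC(C)=CCC[C@@]1(C)[C@H](CC=C(C)C)C[C@](C(=O)C#Cc2cc(OCOC)c(OCOC)cc2OCOC)(CC=C(C)C)C(=O)[C@@]1(CC=C(C)C)C=O | intermediate
26 | ring B ketone with C1 (E)-aldoxime and C5 arylpropynoyl group, aryl tris-MOM ether | CC(C)=CCC[C@@]1(C)[C@H](CC=C(C)C)C[C@](C(=O)C#Cc2cc(OCOC)c(OCOC)cc2OCOC)(CC=C(C)C)C(=O)[C@@]1(CC=C(C)C)/C=N/O | intermediate
27 | nitrile oxide on C1 | CC(C)=CCC[C@@]1(C)[C@H](CC=C(C)C)C[C@](C(=O)C#Cc2cc(OCOC)c(OCOC)cc2OCOC)(CC=C(C)C)C(=O)[C@@]1(CC=C(C)C)C#[N+][O-] | intermediate
28 | bicyclo[3.3.1]nonane-4,9-dione with ring A fused at C2–C3 to a 5-aryl isoxazole | CC(C)=CCC[C@@]1(C)[C@H](CC=C(C)C)C[C@]2(CC=C(C)C)C(=O)[C@@]1(CC=C(C)C)c1noc(-c3cc(OCOC)c(OCOC)cc3OCOC)c1C2=O | intermediate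
29 | enaminone: 2-amino-3-aroylbicyclo[3.3.1]non-2-ene-4,9-dione | CC(C)=CCC[C@@]1(C)[C@H](CC=C(C)C)C[C@]2(CC=C(C)C)C(=O)[C@@]1(CC=C(C)C)C(N)=C(C(=O)c1cc(OCOC)c(OCOC)cc1OCOC)C2=O | intermediate
30 | tris(methoxymethyl) ether of the target (C4 enol drawn) | CC(C)=CCC[C@@]1(C)[C@H](CC=C(C)C)C[C@]2(CC=C(C)C)C(=O)[C@@]1(CC=C(C)C)C(=O)C(C(=O)c1cc(OCOC)c(OCOC)cc1OCOC)=C2O | intermediate
31 | target | CC(C)=CCC[C@@]1(C)[C@H](CC=C(C)C)C[C@]2(CC=C(C)C)C(=O)[C@@]1(CC=C(C)C)C(=O)C(C(=O)c1cc(O)c(O)cc1O)=C2O | target

## Step count and least certain steps

Total: 17 steps. Longest linear sequence: 14 steps (steps 4 to 17, from 6 and 7); the aryl branch (steps 1 to 3) joins at step 8.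

**Step 14 (key step).** The most likely failure is that ring closure is outrun by dimerisation of the nitrile oxide or by cycloaddition to the homoprenyl alkene on C8. To react, the two diaxial arms must bend towards each other, and the closure of a bridged ring in this way is untested. The fallback closes the C2–C3 bond by a polar route. It sets out from 25: MgI2 in CH2Cl2 at 0 °C should add iodide to the ynone and let the resulting allenolate attack the aldehyde (intramolecular iodo-aldol reaction of Baylis–Hillman type), giving the bicyclic β-iodo alcohol F1. Dess–Martin oxidation should give the iodo enedione F2, and aqueous NaHCO3 should hydrolyse this vinylogous acyl iodide. The route is rejoined at 30.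

**Step 11.** The most likely failure is slow or incomplete deprotonation of C1–H, which lies between the quaternary C8 and a ketone flanked by quaternary C5, together with retro-aldol loss of formaldehyde on warming. The fallback avoids a strong base and sets out from 21. Soft enolisation with Me3SiOTf and Et3N should give the tetrasubstituted silyl enol ether F3, the only regioisomer possible. A Mukaiyama aldol reaction with aqueous formaldehyde and Yb(OTf)3 should then deliver the hydroxymethyl ketone. The route is rejoined at 23, which is desilylated to 24 as in step 11.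

**Step 8.** The most likely failure is poor facial selectivity at C5, because the cross-conjugated dienolate is nearly flat and the control is only a 1,3-relationship to C7; retro-aldol cleavage before silylation is the second concern. The fallback moves the C5 chemistry to the saturated ring, where axial attack on a chair is better defined, and sets out from 11.
- Conjugate addition under the conditions of step 9 should give silyl enol ether F4.
- MeLi and 12 should give the C1-prenyl ketone F5.
- LiN(iPr)2 and 12 should alkylate the unhindered C5 methylene to give the C1,C5-diprenyl ketone F6.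
- Kinetic deprotonation at the less encumbered C5–H, addition to 5 and trapping with Et3SiOTf rejoin the route at 21.

**Step 13.** The most likely failure is loss of chemoselectivity: conjugate addition of hydroxylamine to the ynone, or ring closure of the new oxime onto a neighbouring carbonyl group. The fallback forms the oxime before any ynone exists. It sets out from 23, isolated by leaving out the fluoride treatment of step 11.
- Dess–Martin oxidation should give aldehyde F7.
- Hydroxylamine should give oxime F8.
- PhI(OAc)2 should effect the intramolecular cycloaddition onto the non-conjugated alkyne, giving the C4 silyloxy isoxazole F9.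
- HF·pyridine should give carbinol F10.
- Dess–Martin oxidation rejoins the route at 28.

**Step 17.** The most likely failure is acid-promoted cyclisation of a prenyl group onto an enol oxygen of the free triketone, or air oxidation of the hydroxyhydroquinone. The fallback removes the MOM ethers while the triketone is still masked, and sets out from 28. HCl in MeOH should give the isoxazole triphenol F11, and Mo(CO)6 in MeCN/H2O should give the enaminone triphenol F12. Hydrolysis under argon (LiOH in degassed aqueous dioxane, then cold acid) rejoins the route at 31.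

## Further compounds

F1 | step 14 | bicyclic β-iodo alcohol: C2 carbinol, C3 aryl(iodo)methylidene, C4 ketone | CC(C)=CCC[C@@]1(C)[C@H](CC=C(C)C)C[C@]2(CC=C(C)C)C(=O)[C@@]1(CC=C(C)C)C(O)C(=C(I)c1cc(OCOC)c(OCOC)cc1OCOC)C2=O
F2 | step 14 | iodo enedione: 3-[aryl(iodo)methylidene]bicyclo[3.3.1]nonane-2,4,9-trione | CC(C)=CCC[C@@]1(C)[C@H](CC=C(C)C)C[C@]2(CC=C(C)C)C(=O)[C@@]1(CC=C(C)C)C(=O)C(=C(I)c1cc(OCOC)c(OCOC)cc1OCOC)C2=O
F3 | step 11 | tetrasubstituted trimethylsilyl enol ether of 21 (C9=C1) | CC(C)=CCC[C@@]1(C)[C@H](CC=C(C)C)C[C@](C(O[Si](CC)(CC)CC)C#Cc2cc(OCOC)c(OCOC)cc2OCOC)(CC=C(C)C)C(O[Si](C)(C)C)=C1CC=C(C)C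
F4 | step 8 | trimethylsilyl enol ether of 3-homoprenyl-3-methyl-4-prenylcyclohexanone (homoprenyl trans to prenyl) | CC(C)=CCC[C@@]1(C)[C@H](CC=C(C)C)CCC(O[Si](C)(C)C)=C1
F5 | step 8 | 3-homoprenyl-3-methyl-2,4-diprenylcyclohexanone (both C1 epimers) | CC(C)=CCC[C@@]1(C)[C@H](CC=C(C)C)CCC(=O)C1CC=C(C)C
F6 | step 8 | 3-homoprenyl-3-methyl-2,4,6-triprenylcyclohexanone (C1 and C5 epimers) | CC(C)=CCC[C@@]1(C)[C@H](CC=C(C)C)CC(CC=C(C)C)C(=O)C1CC=C(C)C
F7 | step 13 | C1 aldehyde with C4 triethylsilyl ether | CC(C)=CCC[C@@]1(C)[C@H](CC=C(C)C)C[C@](C(O[Si](CC)(CC)CC)C#Cc2cc(OCOC)c(OCOC)cc2OCOC)(CC=C(C)C)C(=O)[C@@]1(CC=C(C)C)C=O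
F8 | step 13 | C1 (E)-aldoxime with C4 triethylsilyl ether | CC(C)=CCC[C@@]1(C)[C@H](CC=C(C)C)C[C@](C(O[Si](CC)(CC)CC)C#Cc2cc(OCOC)c(OCOC)cc2OCOC)(CC=C(C)C)C(=O)[C@@]1(CC=C(C)C)/C=N/O
F9 | step 13 | isoxazole-fused bicycle with C4 triethylsilyloxy group | CC(C)=CCC[C@@]1(C)[C@H](CC=C(C)C)C[C@]2(CC=C(C)C)C(=O)[C@@]1(CC=C(C)C)c1noc(-c3cc(OCOC)c(OCOC)cc3OCOC)c1C2O[Si](CC)(CC)CC
F10 | step 13 | isoxazole-fused bicycle with C4 hydroxy group | CC(C)=CCC[C@@]1(C)[C@H](CC=C(C)C)C[C@]2(CC=C(C)C)C(=O)[C@@]1(CC=C(C)C)c1noc(-c3cc(OCOC)c(OCOC)cc3OCOC)c1C2O
F11 | step 17 | isoxazole-fused bicycle with free 2,4,5-trihydroxyphenyl group | CC(C)=CCC[C@@]1(C)[C@H](CC=C(C)C)C[C@]2(CC=C(C)C)C(=O)[C@@]1(CC=C(C)C)c1noc(-c3cc(O)c(O)cc3O)c1C2=O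
F12 | step 17 | enaminone with free 2,4,5-trihydroxybenzoyl group | CC(C)=CCC[C@@]1(C)[C@H](CC=C(C)C)C[C@]2(CC=C(C)C)C(=O)[C@@]1(CC=C(C)C)C(N)=C(C(=O)c1cc(O)c(O)cc1O)C2=O
A1 | alternative 1 | monocyclic C5-geranyl C5-prenyl C1-prenyl acylphloroglucinol trienone, aryl triacetate | CC(C)=CCC/C(C)=C/C[C@]1(CC=C(C)C)C(=O)C(CC=C(C)C)=C(O)C(C(=O)c2cc(OC(C)=O)c(OC(C)=O)cc2OC(C)=O)=C1O
A2 | alternative 1 | 7-phenylselanyl bicyclo[3.3.1]nonane trione, aryl triacetate | CC(C)=CCC[C@@]1(C)[C@H]([Se]c3ccccc3)C[C@]2(CC=C(C)C)C(=O)[C@@]1(CC=C(C)C)C(=O)C(C(=O)c1cc(OC(C)=O)c(OC(C)=O)cc1OC(C)=O)=C2O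
A3 | alternative 2 | methyl 8-homoprenyl-8-methyl-2,4-dioxo-1,5,7-triprenylcyclooctane-1-carboxylate (C5 epimers) | CC(C)=CCC[C@@]1(C)[C@H](CC=C(C)C)CC(CC=C(C)C)C(=O)CC(=O)[C@]1(CC=C(C)C)C(=O)OC
A4 | alternative 2 | bicyclic trione lacking the C3 aroyl group | CC(C)=CCC[C@@]1(C)[C@H](CC=C(C)C)C[C@]2(CC=C(C)C)C(=O)[C@@]1(CC=C(C)C)C(=O)C=C2O
A5 | alternative 3 | bicyclic C6-oxo C7=C8 enone with homoprenyl on C8, C4 methyl enol ether | CC(C)=CCCC1=CC(=O)[C@]2(CC=C(C)C)C(=O)[C@@]1(CC=C(C)C)C(=O)C=C2OC
A6 | alternative 3 | C6-oxo bicycle with C7 prenyl and C8 methyl in place | CC(C)=CCC[C@@]1(C)[C@H](CC=C(C)C)C(=O)[C@]2(CC=C(C)C)C(=O)[C@@]1(CC=C(C)C)C(=O)C=C2OC
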